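## Retrosynthetic overview

1. Cyclohexene numbering: C1 = CH–aryl, C2=C3(CH3), C6 = C(CH3)(vinyl). The last disconnection is the bond from the quaternary ring carbon C6 to the vinyl CH: C6 is generated as a tertiary radical from a redox-active ester (the carboxyl carbon is a traceless activating group) and alkenylated by the (E)-β-sulfonylstyrene of the second coumarin, anti to the C1 aryl group.
2. Enabling feature: C6 is a fully substituted sp3 ring carbon whose only stereogenic neighbour is C1–H(aryl). The ring has aryl at C1 next to C6 and CH3 at C3 para to C6, the ortho/para pattern of a Diels–Alder adduct of a 1-aryl-3-methylbutadiene with a methacrylic dienophile. The C6 configuration of the precursor is erased in the planar radical, so only C1 must be set beforehand.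
3. Ring order: both benzopyranone (coumarin) rings first, by Wittig–lactonisation of a brominated salicylaldehyde to 6-bromo-7-methoxycoumarin, the common origin of both halves. The cyclohexene ring follows by a catalytic enantioselective Diels–Alder reaction, which sets C1. The key step closes no ring.
4. Both coupling partners come from the bromocoumarin by Heck reactions: with 2-methylbut-3-en-2-ol (then dehydration to the diene) and with phenyl vinyl sulfone (the radical acceptor).

Key step: step 9

Remark (assumption): the Diels–Alder step is taken to be endo-selective for the formyl group and to follow the usual facial model of the protonated oxazaborolidine; were the exo mode to dominate, the enantiomeric catalyst would supply the same configuration at the aryl-bearing carbon, and the resulting epimer at the quaternary carbon would converge in step 9.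

## Route

Step 1
Reactants: 1 2-hydroxy-4-methoxybenzaldehyde
Product: 2 5-bromo-2-hydroxy-4-methoxybenzaldehyde
Conditions: NBS (1.05 equiv), NH4OAc (cat.), MeCN, 0 °C to rt
Reagents that add atoms: N-bromosuccinimide, O=C1CCC(=O)N1Br
Why: Electrophilic aromatic bromination: C5 is para to the hydroxyl and ortho to the methoxy group and is less hindered than C3, so the bromine should enter there selectively.

Step 2
Reactants: 2 5-bromo-2-hydroxy-4-methoxybenzaldehyde; 3 ethyl 2-(triphenyl-λ5-phosphanylidene)acetate
Product: 5 6-bromo-7-methoxy-2H-chromen-2-one, via o-hydroxycinnamate ester 4 (not isolated)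
Conditions: PhNEt2, reflux (ca. 215 °C)
Reagents that add atoms: none
Why: Wittig olefination followed by thermal E-to-Z isomerisation and lactonisation (the classical salicylaldehyde route to coumarins) should close the pyranone ring with loss of ethanol, the aryl bromide being inert under these conditions.

Step 3
Reactants: 5 6-bromo-7-methoxy-2H-chromen-2-one; 6 2-methylbut-3-en-2-ol
Product: 7 6-[(1E)-3-hydroxy-3-methylbut-1-en-1-yl]-7-methoxy-2H-chromen-2-one
Conditions: Pd(OAc)2 (5 mol%), P(o-tol)3 (10 mol%), Et3N, DMF, 100 °C
Reagents that add atoms: none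
Why: Heck reaction: syn-carbopalladation at the unsubstituted alkene terminus and syn-β-hydride elimination should give the E-styrenyl tertiary alcohol, which cannot isomerise to a ketone because the carbinol carbon is fully substituted.

Step 4
Reactants: 7 6-[(1E)-3-hydroxy-3-methylbut-1-en-1-yl]-7-methoxy-2H-chromen-2-one
Product: 9 7-methoxy-6-[(1E)-3-methylbuta-1,3-dien-1-yl]-2H-chromen-2-one, via allylic sulfamate ester 8 (not isolated)
Conditions: methyl N-(triethylammoniosulfonyl)carbamate (Burgess reagent, 1.5 equiv), BHT (cat.), THF, rt to 50 °C; diene used at once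
Reagents that add atoms: none
Why: Dehydration by syn-elimination of the sulfamate ester: only the methyl hydrogens are available, so the 1,3-diene should form under neutral conditions mild enough to hold back its Diels–Alder self-dimerisation.

Step 5
Reactants: 9 7-methoxy-6-[(1E)-3-methylbuta-1,3-dien-1-yl]-2H-chromen-2-one; 10 methacrolein (2-methylprop-2-enal, excess)
Product: 11 (1R,2R)-2-(7-methoxy-2-oxo-2H-chromen-6-yl)-1,4-dimethylcyclohex-3-ene-1-carbaldehyde (formyl cis to aryl)
Conditions: (R)-B-(o-tolyl)oxazaborolidine from (R)-α,α-diphenylprolinol, activated with Tf2NH (20 mol%), CH2Cl2, −78 to −40 °C; chromatography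
Reagents that add atoms: none
Why: Catalytic enantioselective Diels–Alder reaction: the cationic oxazaborolidine binds the s-trans enal and shields one enantioface, the larger diene coefficient at the CH2 terminus pairs with the enal β-carbon (aryl ortho and ring methyl para to the formyl-bearing carbon), and endo approach should give the (1R,2R) adduct, whose aryl-bearing stereocentre is the only one carried to the target; the minor exo adduct, which has the opposite configuration at that carbon, is removed by chromatography.

Step 6
Reactants: 11 (1R,2R)-2-(7-methoxy-2-oxo-2H-chromen-6-yl)-1,4-dimethylcyclohex-3-ene-1-carbaldehyde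
Product: 12 (1R,2R)-2-(7-methoxy-2-oxo-2H-chromen-6-yl)-1,4-dimethylcyclohex-3-ene-1-carboxylic acid
Conditions: NaClO2, NaH2PO4, 2-methyl-2-butene (excess), t-BuOH/H2O, 0 °C to rt
Reagents that add atoms: sodium chlorite, [Na+].[O-]Cl=O
Why: Pinnick oxidation: chlorous acid should oxidise the hindered, non-enolisable aldehyde to the acid without touching either stereocentre, while 2-methyl-2-butene intercepts the hypochlorous acid that could otherwise attack the ring alkene or the methoxyarene.

Step 7
Reactants: 12 (1R,2R)-2-(7-methoxy-2-oxo-2H-chromen-6-yl)-1,4-dimethylcyclohex-3-ene-1-carboxylic acid; 13 N-hydroxyphthalimide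
Product: 14 1,3-dioxoisoindolin-2-yl (1R,2R)-2-(7-methoxy-2-oxo-2H-chromen-6-yl)-1,4-dimethylcyclohex-3-ene-1-carboxylate
Conditions: DIC (1.2 equiv), DMAP (cat.), CH2Cl2, rt
Reagents that add atoms: none
Why: Carbodiimide (Steglich-type) esterification with N-hydroxyphthalimide should give the redox-active ester without affecting the stereocentres.

Step 8
Reactants: 5 6-bromo-7-methoxy-2H-chromen-2-one; 15 phenyl vinyl sulfone
Product: 16 7-methoxy-6-[(E)-2-(phenylsulfonyl)ethenyl]-2H-chromen-2-one
Conditions: Pd(OAc)2 (5 mol%), P(o-tol)3 (10 mol%), Et3N, DMF, 100 °C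
Reagents that add atoms: none
Why: Heck reaction with an electron-poor alkene: arylation at the unsubstituted terminus and syn-β-hydride elimination should give the E-β-arylvinyl sulfone.

Step 9
Reactants: 14 1,3-dioxoisoindolin-2-yl (1R,2R)-2-(7-methoxy-2-oxo-2H-chromen-6-yl)-1,4-dimethylcyclohex-3-ene-1-carboxylate; 16 7-methoxy-6-[(E)-2-(phenylsulfonyl)ethenyl]-2H-chromen-2-one (3 equiv)
Product: 18 7-methoxy-6-[(1S,6R)-6-[(E)-2-(7-methoxy-2-oxo-2H-chromen-6-yl)ethenyl]-3,6-dimethylcyclohex-2-en-1-yl]-2H-chromen-2-one, via tertiary cyclohexenyl radical 17 (not isolated)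
Conditions: Ru(bpy)3(PF6)2 (2 mol%), Hantzsch ester (1.5 equiv), i-Pr2NEt (2 equiv), degassed CH2Cl2 (ca. 0.5 M in 16), blue LEDs (450 nm), rt
Reagents that add atoms: none
Why: Single-electron reduction of the N-acyloxyphthalimide by the photoreduced Ru(I) species (Hantzsch ester as terminal reductant) should fragment it to CO2, phthalimide anion and the tertiary radical 17, which adds to the sulfonyl-bearing carbon of 16 to give a benzylic radical that expels PhSO2• by β-scission and leaves the E-alkene. The closest known reaction type is the photoredox decarboxylative alkenylation of redox-active esters and free acids with β-aryl vinyl sulfones, together with the diastereoselective coupling of tertiary ring radicals from N-acyloxyphthalimides with radical acceptors. No ring is closed. The new quaternary stereocentre is controlled by the adjacent aryl-bearing CH: in the planar radical the aryl group should sit pseudoaxial to avoid allylic-type strain with the radical's methyl group and block one face, so the acceptor bonds anti to it (alkenyl trans to aryl, methyl cis), and because the radical is planar the configuration of the quaternary carbon in 14 does not matter. The step needs face selectivity (secured by that neighbouring aryl group), addition at the α-sulfonyl carbon rather than at a coumarin C3=C4 bond (secured by formation of the benzylic radical, the sulfone activation and the excess of 16) and retention of the E geometry (secured by the low triplet energy of the Ru sensitiser and by reversible sulfonyl-radical addition).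

## Compound list

1 | 2-hydroxy-4-methoxybenzaldehyde | COc1ccc(C=O)c(O)c1 | starting material
2 | 5-bromo-2-hydroxy-4-methoxybenzaldehyde | COc1cc(O)c(C=O)cc1Br | intermediate
3 | ethyl 2-(triphenyl-λ5-phosphanylidene)acetate | CCOC(=O)C=P(c1ccccc1)(c1ccccc1)c1ccccc1 | starting material
4 | ethyl (E)-3-(5-bromo-2-hydroxy-4-methoxyphenyl)prop-2-enoate (not isolated) | CCOC(=O)/C=C/c1cc(Br)c(OC)cc1O | intermediate
5 | 6-bromo-7-methoxy-2H-chromen-2-one | COc1cc2oc(=O)ccc2cc1Br | intermediate
6 | 2-methylbut-3-en-2-ol | CC(C)(O)C=C | starting material
7 | 6-[(1E)-3-hydroxy-3-methylbut-1-en-1-yl]-7-methoxy-2H-chromen-2-one | COc1cc2oc(=O)ccc2cc1/C=C/C(C)(C)O | intermediate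
8 | methyl N-{[(3E)-4-(7-methoxy-2-oxo-2H-chromen-6-yl)-2-methylbut-3-en-2-yl]oxysulfonyl}carbamate (triethylammonium salt in the flask, not isolated) | COC(=O)NS(=O)(=O)OC(C)(C)/C=C/c1cc2ccc(=O)oc2cc1OC | intermediate
9 | 7-methoxy-6-[(1E)-3-methylbuta-1,3-dien-1-yl]-2H-chromen-2-one | COc1cc2oc(=O)ccc2cc1/C=C/C(C)=C | intermediate
10 | methacrolein (2-methylprop-2-enal) | CC(=C)C=O | starting material
11 | (1R,2R)-2-(7-methoxy-2-oxo-2H-chromen-6-yl)-1,4-dimethylcyclohex-3-ene-1-carbaldehyde | O=C[C@]1(C)CCC(C)=C[C@@H]1c1cc2ccc(=O)oc2cc1OC | intermediate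
12 | (1R,2R)-2-(7-methoxy-2-oxo-2H-chromen-6-yl)-1,4-dimethylcyclohex-3-ene-1-carboxylic acid | OC(=O)[C@]1(C)CCC(C)=C[C@@H]1c1cc2ccc(=O)oc2cc1OC | intermediate
13 | N-hydroxyphthalimide | O=C1c2ccccc2C(=O)N1O | starting material
14 | 1,3-dioxoisoindolin-2-yl (1R,2R)-2-(7-methoxy-2-oxo-2H-chromen-6-yl)-1,4-dimethylcyclohex-3-ene-1-carboxylate | O=C(ON1C(=O)c2ccccc2C1=O)[C@]1(C)CCC(C)=C[C@@H]1c1cc2ccc(=O)oc2cc1OC | intermediate
15 | phenyl vinyl sulfone | C=CS(=O)(=O)c1ccccc1 | starting material
16 | 7-methoxy-6-[(E)-2-(phenylsulfonyl)ethenyl]-2H-chromen-2-one | COc1cc2oc(=O)ccc2cc1/C=C/S(=O)(=O)c1ccccc1 | intermediate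
17 | 2-(7-methoxy-2-oxo-2H-chromen-6-yl)-1,4-dimethylcyclohex-3-en-1-yl radical, aryl-bearing stereocentre as in 14 (not isolated) | C[C]1CCC(C)=C[C@@H]1c1cc2ccc(=O)oc2cc1OC | intermediate
18 | 7-methoxy-6-[(1S,6R)-6-[(E)-2-(7-methoxy-2-oxo-2H-chromen-6-yl)ethenyl]-3,6-dimethylcyclohex-2-en-1-yl]-2H-chromen-2-one | COc1cc2oc(=O)ccc2cc1/C=C/[C@@]1(C)CCC(C)=C[C@@H]1c1cc2ccc(=O)oc2cc1OC | target

## Step count and risks

Total steps: 9. Longest linear sequence: 8 steps (1, 2, 3, 4, 5, 6, 7, 9); step 8 is a one-step branch from 5.

**Step 9 (most at risk).** The tertiary radical may rearrange before capture, by a 1,2-aryl shift or by a homoallyl/cyclopropylcarbinyl vinyl shift. It may also add to a coumarin C3=C4 bond, or the face selectivity at the radical carbon may be insufficient. The fallback replaces free-acceptor addition–elimination with a nickel-catalysed decarboxylative Negishi-type alkenylation, in which the radical is captured by an alkenylnickel species and the bond is made by reductive elimination. It sets out from bromide 5 and redox-active ester 14. A Heck reaction of 5 with acrylic acid (Pd(OAc)2, P(o-tol)3, Et3N, DMF) should give (E)-3-(7-methoxy-2-oxo-2H-chromen-6-yl)prop-2-enoic acid F1. Hunsdiecker-type iododecarboxylation (N-iodosuccinimide, cat. Et3N, MeCN) should convert it to 6-[(E)-2-iodoethenyl]-7-methoxy-2H-chromen-2-one F2. Zinc insertion (Zn dust, LiCl, THF) should give the (E)-alkenylzinc iodide F3. Coupling of F3 with 14 under Ni(acac)2/2,2'-bipyridine (THF/DMF, rt) would return to the route at 18.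

**Step 5.** The electron-rich diene may oligomerise under the acidic catalyst, the Lewis acid may be bound by the coumarin carbonyl, or the enantioface or endo/exo control may be insufficient. The fallback replaces asymmetric catalysis by resolution. It sets out from diene 9: a Diels–Alder reaction with methacrolein 10 under an achiral Lewis acid (EtAlCl2, CH2Cl2, −78 °C) should give the endo aldehyde 11 together with its enantiomer, (1S,2S)-2-(7-methoxy-2-oxo-2H-chromen-6-yl)-1,4-dimethylcyclohex-3-ene-1-carbaldehyde F4. The two would be separated by preparative chromatography on a chiral stationary phase, and the route is rejoined at 11.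

**Step 4.** The diene may dimerise by Diels–Alder self-reaction or polymerise during its formation and isolation, or the sulfamate may undergo allylic transposition instead of elimination. The fallback avoids the alcohol and the dehydration. It sets out from bromide 5: a Suzuki–Miyaura coupling with 4,4,5,5-tetramethyl-2-[(1E)-3-methylbuta-1,3-dien-1-yl]-1,3,2-dioxaborolane F5 (from 2-methylbut-1-en-3-yne and pinacolborane by zirconocene-catalysed hydroboration) under Pd(dppf)Cl2, K3PO4, THF/H2O at 40–50 °C should give the diene directly, at a temperature where self-dimerisation should be slow. It returns to the route at 9.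

## Further compounds

F1 | step 9 | (E)-3-(7-methoxy-2-oxo-2H-chromen-6-yl)prop-2-enoic acid | COc1cc2oc(=O)ccc2cc1/C=C/C(=O)O
F2 | step 9 | 6-[(E)-2-iodoethenyl]-7-methoxy-2H-chromen-2-one | COc1cc2oc(=O)ccc2cc1/C=C/I
F3 | step 9 | [(E)-2-(7-methoxy-2-oxo-2H-chromen-6-yl)ethenyl]zinc iodide | COc1cc2oc(=O)ccc2cc1/C=C/[Zn]I
F4 | step 5 | (1S,2S)-2-(7-methoxy-2-oxo-2H-chromen-6-yl)-1,4-dimethylcyclohex-3-ene-1-carbaldehyde | O=C[C@@]1(C)CCC(C)=C[C@H]1c1cc2ccc(=O)oc2cc1OC
F5 | step 4 | 4,4,5,5-tetramethyl-2-[(1E)-3-methylbuta-1,3-dien-1-yl]-1,3,2-dioxaborolane | CC(=C)/C=C/B1OC(C)(C)C(C)(C)O1
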